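**Plan**

- Retrosynthesis: the flavanone is first taken back to the flavone (C2–H and C3–H removed). Ring B is then cut at C1'–C2' and C5'–C6' into a 2-ethynylchromone (supplying C1' and C6') and a 2-silyloxy-3-alkylbuta-1,3-diene (supplying C2'–C5') that already carries the complete hydrated geranyl chain. The chromone is cut at C2–C3 and O1–C2, the diene at the bond between C3' and the side-chain CH2 and at its C2' methylene.
- Enabling feature: ring B is a 1,2,4-trisubstituted benzene whose C4' oxygen is para to C1' and ortho to the C3' chain. This is the pattern a 2-silyloxy-3-alkyldiene leaves on a terminal alkyne once two hydrogens are removed.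
- Forward order: rings A and C (chromone) from trihydroxyacetophenone; side chain from geranyl acetate, joined to methyl acetoacetate and converted into the diene; ring B by Diels–Alder reaction and aromatisation; then reduction of ring C and desilylation.
- Stereochemistry: the E-olefin comes from geranyl acetate. (S)-C2 is set by ligand-controlled CuH conjugate reduction of the flavone (hydride to the Re face of C2).

Key step: step 9

Remark: the (S)-ligand in step 10 is assumed, by analogy with related β-substituted enones, to deliver hydride to the Re face of C2; if a model flavone shows the opposite sense, the (R)-ligand is used instead.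

**Route**

Step 1
Reactants: 1 2',4',6'-trihydroxyacetophenone; 2 ethyl 2,2-diethoxyacetate
Product: 5 5,7-dihydroxy-4-oxo-4H-chromene-2-carbaldehyde, via diketone acetal 3 (not isolated), via chromone acetal 4 (not isolated)
Conditions: LiN(SiMe3)2 (4.3 equiv), THF, –78 to –10 °C; 2, –10 °C to rt; AcOH quench, evaporate; AcOH, cat. H2SO4, 90 °C; then 2 M aq HCl, 60 °C
Reagents that add atoms: water, O
Why: Crossed Claisen condensation of the lithium polyanion of 1 with the non-enolisable, alkoxy-activated ester 2 gives the 1,3-diketone, which undergoes the usual acid cyclodehydration of o-hydroxyaryl 1,3-diketones to the chromone (the two ortho hydroxyls are equivalent, so only one chromone can form), and aqueous acid then hydrolyses the acetal to the aldehyde.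

Step 2
Reactants: 5 5,7-dihydroxy-4-oxo-4H-chromene-2-carbaldehyde
Product: 6 2-ethynyl-5,7-dihydroxy-4H-chromen-4-one
Conditions: dimethyl (1-diazo-2-oxopropyl)phosphonate (1.3 equiv), K2CO3 (4 equiv), MeOH, 0 °C to rt; work-up at pH 4
Reagents that add atoms: dimethyl (1-diazo-2-oxopropyl)phosphonate, COP(=O)(OC)C(=[N+]=[N-])C(C)=O
Why: Ohira–Bestmann homologation, in which methanolysis of the reagent gives the diazomethylphosphonate anion that olefinates the aldehyde and loses N2 with a 1,2-hydrogen shift to the terminal alkyne, while the phenoxides formed in the basic medium lower the electrophilicity of the chromone towards methoxide.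

Step 3
Reactants: 6 2-ethynyl-5,7-dihydroxy-4H-chromen-4-one
Product: 7 5,7-bis(tert-butyldimethylsilyloxy)-2-ethynyl-4H-chromen-4-one
Conditions: TBSOTf (2.3 equiv), 2,6-lutidine (3 equiv), CH2Cl2, 0 °C to rt
Reagents that add atoms: tert-butyldimethylsilyl triflate, CC(C)(C)[Si](C)(C)OS(=O)(=O)C(F)(F)F
Why: Silyl triflate O-silylation of both phenols, in which reversible silylation of the chromone carbonyl breaks the hydrogen bond of the 5-hydroxyl so that this hindered peri position is also capped, and the hindered pyridine base does not add to the activated alkyne.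

Step 4
Reactants: 8 geranyl acetate
Product: 11 (2E)-3,7-dimethyloct-2-ene-1,7-diol, via organomercurial 9 (not isolated), via hydroxy acetate 10 (not isolated)
Conditions: Hg(OAc)2 (1.05 equiv), THF–H2O, rt; then 3 M aq NaOH, NaBH4, 0 °C; then MeOH, rt
Reagents that add atoms: water, O
Why: Markovnikov oxymercuration–demercuration should take place only at the remote 6,7-double bond because the allylic acetate deactivates the 2,3-double bond, and the alkaline medium of the reduction then saponifies the acetate, the E-olefin being untouched.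

Step 5
Reactants: 11 (2E)-3,7-dimethyloct-2-ene-1,7-diol
Product: 12 (6E)-8-bromo-2,6-dimethyloct-6-en-2-ol
Conditions: NBS (1.1 equiv), Me2S (1.3 equiv), CH2Cl2, –20 to 0 °C; used without storage
Reagents that add atoms: N-bromosuccinimide, O=C1CCC(=O)N1Br
Why: Corey–Kim halogenation, in which only the unhindered allylic alkoxysulfonium salt is displaced by bromide (SN2, no allylic transposition, E geometry kept) while the tertiary alcohol is returned unchanged.

Step 6
Reactants: 12 (6E)-8-bromo-2,6-dimethyloct-6-en-2-ol; 13 methyl acetoacetate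
Product: 14 methyl (4E)-2-acetyl-9-hydroxy-5,9-dimethyldec-4-enoate (racemic)
Conditions: 13 (1.6 equiv), NaH (1.5 equiv), THF, 0 °C; then 12, 0 °C to rt
Reagents that add atoms: none
Why: Acetoacetic ester alkylation, an SN2 C-alkylation of the sodium enolate at the primary allylic bromide; the enolate is too weak a base to deprotonate the tertiary alcohol and the excess of 13 suppresses dialkylation.

Step 7
Reactants: 14 methyl (4E)-2-acetyl-9-hydroxy-5,9-dimethyldec-4-enoate (racemic)
Product: 17 (5E)-10-hydroxy-6,10-dimethyl-3-methylideneundec-5-en-2-one, via keto acid 15 (not isolated), via Mannich acid 16 (not isolated)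
Conditions: LiOH, THF–H2O, 0 °C to rt; then AcOH (to pH 6–7), 37% aq CH2O, Et2NH, rt to 40 °C
Reagents that add atoms: formaldehyde, C=O
Why: Saponification followed by decarboxylative Mannich methylenation, in which the β-keto acid adds to the iminium ion from formaldehyde and diethylamine and the adduct loses CO2 and the amine, so that the methylene group appears only on the carbon that carried the carboxyl group.

Step 8
Reactants: 17 (5E)-10-hydroxy-6,10-dimethyl-3-methylideneundec-5-en-2-one
Product: 19 2-(tert-butyldimethylsilyloxy)-3-[(2E)-3,7-dimethyl-7-(triethylsilyloxy)oct-2-en-1-yl]buta-1,3-diene, via triethylsilyl ether 18 (not isolated)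
Conditions: TESOTf (1.05 equiv), 2,6-lutidine (1.5 equiv), CH2Cl2, –78 to –40 °C; then Et3N (3 equiv), TBSOTf (1.3 equiv), –40 to 0 °C; chromatography on Et3N-deactivated silica
Reagents that add atoms: triethylsilyl triflate, CC[Si](CC)(CC)OS(=O)(=O)C(F)(F)F; tert-butyldimethylsilyl triflate, CC(C)(C)[Si](C)(C)OS(=O)(=O)C(F)(F)F
Why: O-Silylation of the tertiary alcohol with the weak pyridine base (which does not enolise the ketone at low temperature) is followed by soft enolisation of the methyl ketone with silyl triflate and triethylamine to the 2-silyloxydiene, the methyl group being the only enolisable position.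

Step 9
Reactants: 7 5,7-bis(tert-butyldimethylsilyloxy)-2-ethynyl-4H-chromen-4-one; 19 2-(tert-butyldimethylsilyloxy)-3-[(2E)-3,7-dimethyl-7-(triethylsilyloxy)oct-2-en-1-yl]buta-1,3-diene
Product: 21 5,7-bis(tert-butyldimethylsilyloxy)-2-{4-(tert-butyldimethylsilyloxy)-3-[(2E)-3,7-dimethyl-7-(triethylsilyloxy)oct-2-en-1-yl]phenyl}-4H-chromen-4-one, via cyclohexadiene 20 (not isolated)
Conditions: 7 (1.2 equiv), 19, PhMe, BHT (cat.), 130 °C, sealed tube; then DDQ (1.05 equiv), 0 °C to rt
Reagents that add atoms: none
Why: The alkyne of 7 is electron-poor because it is conjugated through C2=C3 with the chromone carbonyl (a vinylogous ynone), so it should act as dienophile in a concerted, normal-electron-demand [4+2] cycloaddition with the electron-rich diene 19, forming C1'–C2' and C5'–C6' and closing ring B as a six-membered carbocycle by intermolecular cycloaddition (the 1-silyloxycyclohexa-1,4-diene 20). The closest known reaction type is the Diels–Alder reaction of 2-silyloxybuta-1,3-dienes with conjugated ynones and propiolates followed by quinone dehydrogenation to the aryl silyl ether. DDQ then abstracts hydride from a doubly allylic ring CH2 of 20 and loss of a proton aromatises ring B, which should be much faster than attack on the benzylic–allylic CH2 of the side chain when one equivalent is used in the cold. No stereocentre is formed and the E-olefin is carried through from the diene. The selectivity needed is regiochemical (silyloxy para to the chromone, chain meta): the largest HOMO coefficient of the diene lies on C1 next to the silyloxy-bearing carbon, since the oxygen donor outweighs the C3 alkyl group, and the largest LUMO coefficient of the dienophile lies on the terminal alkyne carbon, so these two atoms bond; the unhindered alkyne should react in preference to the trisubstituted, oxygen-deactivated C2=C3 bond, and 7 is kept in slight excess so that no dienol ether remains when the quinone is added.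

Step 10
Reactants: 21 5,7-bis(tert-butyldimethylsilyloxy)-2-{4-(tert-butyldimethylsilyloxy)-3-[(2E)-3,7-dimethyl-7-(triethylsilyloxy)oct-2-en-1-yl]phenyl}-4H-chromen-4-one
Product: 23 (2S)-5,7-bis(tert-butyldimethylsilyloxy)-2-{4-(tert-butyldimethylsilyloxy)-3-[(2E)-3,7-dimethyl-7-(triethylsilyloxy)oct-2-en-1-yl]phenyl}-2,3-dihydro-4H-chromen-4-one, via silyl enol ether 22 (not isolated)
Conditions: Cu(OAc)2 (5 mol %), (S)-DTBM-SEGPHOS (5.5 mol %), (EtO)2MeSiH (3 equiv), PhMe, 0 °C to rt; then AcOH, THF–H2O, 0 °C
Reagents that add atoms: none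
Why: Asymmetric conjugate reduction with a bisphosphine-ligated CuH (known for chromones and β-aryl enones), in which the chiral ligand directs hydride to the Re face of C2 and so creates the (S) centre, the copper enolate is trapped by the silane as a silyl enol ether that cannot open to the chalcone, and mild acid hydrolysis releases the ketone without epimerising C2; silyl ethers and the isolated trisubstituted olefin are inert to CuH.

Step 11
Reactants: 23 (2S)-5,7-bis(tert-butyldimethylsilyloxy)-2-{4-(tert-butyldimethylsilyloxy)-3-[(2E)-3,7-dimethyl-7-(triethylsilyloxy)oct-2-en-1-yl]phenyl}-2,3-dihydro-4H-chromen-4-one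
Product: 24 (2S)-5,7-dihydroxy-2-{4-hydroxy-3-[(2E)-7-hydroxy-3,7-dimethyloct-2-en-1-yl]phenyl}-2,3-dihydro-4H-chromen-4-one
Conditions: HF·pyridine (excess), pyridine–THF, 0 °C to rt
Reagents that add atoms: none
Why: Fluoride desilylation under buffered acidic conditions removes the three aryl silyl ethers and the tertiary triethylsilyl ether without generating free phenoxide, so neither base-induced ring opening and racemisation of the flavanone nor acid-induced cyclisation of the phenol onto the side-chain olefin is expected.

**Compound list**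

1 | 2',4',6'-trihydroxyacetophenone | CC(=O)c1c(O)cc(O)cc1O | starting material
2 | ethyl 2,2-diethoxyacetate | CCOC(=O)C(OCC)OCC | starting material
3 | 4,4-diethoxy-1-(2,4,6-trihydroxyphenyl)butane-1,3-dione (not isolated) | CCOC(OCC)C(=O)CC(=O)c1c(O)cc(O)cc1O | intermediate
4 | 2-(diethoxymethyl)-5,7-dihydroxy-4H-chromen-4-one (not isolated) | CCOC(OCC)c1cc(=O)c2c(O)cc(O)cc2o1 | intermediate
5 | 5,7-dihydroxy-4-oxo-4H-chromene-2-carbaldehyde | O=Cc1cc(=O)c2c(O)cc(O)cc2o1 | intermediate
6 | 2-ethynyl-5,7-dihydroxy-4H-chromen-4-one | C#Cc1cc(=O)c2c(O)cc(O)cc2o1 | intermediate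
7 | 5,7-bis(tert-butyldimethylsilyloxy)-2-ethynyl-4H-chromen-4-one | C#Cc1cc(=O)c2c(O[Si](C)(C)C(C)(C)C)cc(O[Si](C)(C)C(C)(C)C)cc2o1 | intermediate
8 | geranyl acetate, (2E)-3,7-dimethylocta-2,6-dien-1-yl acetate | CC(C)=CCC/C(C)=C/COC(C)=O | starting material
9 | (2E)-6-(acetoxymercurio)-7-hydroxy-3,7-dimethyloct-2-en-1-yl acetate, racemic at C6 (not isolated) | CC(=O)OC/C=C(\C)CCC([Hg]OC(C)=O)C(C)(C)O | intermediate
10 | (2E)-7-hydroxy-3,7-dimethyloct-2-en-1-yl acetate (not isolated) | CC(=O)OC/C=C(\C)CCCC(C)(C)O | intermediate
11 | (2E)-3,7-dimethyloct-2-ene-1,7-diol | OC/C=C(\C)CCCC(C)(C)O | intermediate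
12 | (6E)-8-bromo-2,6-dimethyloct-6-en-2-ol | BrC/C=C(\C)CCCC(C)(C)O | intermediate
13 | methyl acetoacetate | CC(=O)CC(=O)OC | starting material
14 | methyl (4E)-2-acetyl-9-hydroxy-5,9-dimethyldec-4-enoate, racemic | COC(=O)C(C(C)=O)C/C=C(\C)CCCC(C)(C)O | intermediate
15 | (4E)-2-acetyl-9-hydroxy-5,9-dimethyldec-4-enoic acid, racemic (not isolated) | OC(=O)C(C(C)=O)C/C=C(\C)CCCC(C)(C)O | intermediate
16 | (4E)-2-acetyl-2-[(diethylamino)methyl]-9-hydroxy-5,9-dimethyldec-4-enoic acid, racemic (not isolated) | CCN(CC)CC(C(C)=O)(C(=O)O)C/C=C(\C)CCCC(C)(C)O | intermediate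
17 | (5E)-10-hydroxy-6,10-dimethyl-3-methylideneundec-5-en-2-one | CC(=O)C(=C)C/C=C(\C)CCCC(C)(C)O | intermediate
18 | (5E)-6,10-dimethyl-3-methylidene-10-(triethylsilyloxy)undec-5-en-2-one (not isolated) | CC(=O)C(=C)C/C=C(\C)CCCC(C)(C)O[Si](CC)(CC)CC | intermediate
19 | 2-(tert-butyldimethylsilyloxy)-3-[(2E)-3,7-dimethyl-7-(triethylsilyloxy)oct-2-en-1-yl]buta-1,3-diene | C=C(O[Si](C)(C)C(C)(C)C)C(=C)C/C=C(\C)CCCC(C)(C)O[Si](CC)(CC)CC | intermediate
20 | 5,7-bis(tert-butyldimethylsilyloxy)-2-{4-(tert-butyldimethylsilyloxy)-5-[(2E)-3,7-dimethyl-7-(triethylsilyloxy)oct-2-en-1-yl]cyclohexa-1,4-dien-1-yl}-4H-chromen-4-one (not isolated) | C/C(=C\CC1=C(O[Si](C)(C)C(C)(C)C)CC=C(C1)c1cc(=O)c2c(O[Si](C)(C)C(C)(C)C)cc(O[Si](C)(C)C(C)(C)C)cc2o1)CCCC(C)(C)O[Si](CC)(CC)CC | intermediate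
21 | 5,7-bis(tert-butyldimethylsilyloxy)-2-{4-(tert-butyldimethylsilyloxy)-3-[(2E)-3,7-dimethyl-7-(triethylsilyloxy)oct-2-en-1-yl]phenyl}-4H-chromen-4-one | C/C(=C\Cc1cc(-c2cc(=O)c3c(O[Si](C)(C)C(C)(C)C)cc(O[Si](C)(C)C(C)(C)C)cc3o2)ccc1O[Si](C)(C)C(C)(C)C)CCCC(C)(C)O[Si](CC)(CC)CC | intermediate
22 | (2S)-5,7-bis(tert-butyldimethylsilyloxy)-2-{4-(tert-butyldimethylsilyloxy)-3-[(2E)-3,7-dimethyl-7-(triethylsilyloxy)oct-2-en-1-yl]phenyl}-4-{[diethoxy(methyl)silyl]oxy}-2H-chromene (not isolated) | C/C(=C\Cc1cc([C@@H]2C=C(O[Si](C)(OCC)OCC)c3c(O[Si](C)(C)C(C)(C)C)cc(O[Si](C)(C)C(C)(C)C)cc3O2)ccc1O[Si](C)(C)C(C)(C)C)CCCC(C)(C)O[Si](CC)(CC)CC | intermediate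
23 | (2S)-5,7-bis(tert-butyldimethylsilyloxy)-2-{4-(tert-butyldimethylsilyloxy)-3-[(2E)-3,7-dimethyl-7-(triethylsilyloxy)oct-2-en-1-yl]phenyl}-2,3-dihydro-4H-chromen-4-one | C/C(=C\Cc1cc([C@@H]2CC(=O)c3c(O[Si](C)(C)C(C)(C)C)cc(O[Si](C)(C)C(C)(C)C)cc3O2)ccc1O[Si](C)(C)C(C)(C)C)CCCC(C)(C)O[Si](CC)(CC)CC | intermediate
24 | (2S)-5,7-dihydroxy-2-{4-hydroxy-3-[(2E)-7-hydroxy-3,7-dimethyloct-2-en-1-yl]phenyl}-2,3-dihydro-4H-chromen-4-one | C/C(=C\Cc1cc([C@@H]2CC(=O)c3c(O)cc(O)cc3O2)ccc1O)CCCC(C)(C)O | target

**Step count**

Total step count: 11. Longest linear sequence: 8 steps (steps 4 to 11, from geranyl acetate).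

**Steps most likely to fail**

Step 9. The alkyne is activated only through the vinylogous chromone carbonyl, so the cycloaddition may be slower than thermal loss of the dienol ether, and bonding steered by the C3 alkyl group of the diene may erode the para orientation. The fallback sets out from 7 and 19 and replaces the concerted thermal reaction by the cobalt-catalysed neutral Diels–Alder reaction of terminal alkynes with 2-silyloxydienes (CoBr2(dppe), Zn, ZnI2, CH2Cl2, rt). This proceeds through a cobaltacycle at low-valent cobalt, needs no LUMO-lowered alkyne, and with this ligand is known to place the alkyne substituent para to the silyloxy group of 2-silyloxybutadienes; whether that holds for this 2,3-disubstituted diene is untested. The cyclohexadiene 20 so formed would be oxidised with DDQ and the route rejoined at 21; new compounds: none F0.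

Step 10. Hydride delivery may show poor facial selectivity, or turnover may stall on the hindered peri-silyloxy flavone. The fallback sets out from 21 and obtains the stereocentre by resolution instead of asymmetric catalysis. Non-selective conjugate reduction with LiBH(s-Bu)3 (THF, –78 °C, then AcOH) would give the racemic silylated flavanone F1. Preparative chromatography on a chiral stationary phase would then separate 23, where the route is rejoined, from the (2R)-enantiomer F2.

Step 2. Conjugate addition of methoxide to the electron-poor alkyne, or base-induced opening of the pyranone ring, may compete during the homologation in basic methanol. The fallback sets out from 5 and reverses the order of protection and homologation under aprotic conditions. Silylation (TBSOTf, 2,6-lutidine, CH2Cl2) would give 5,7-bis(tert-butyldimethylsilyloxy)-4-oxo-4H-chromene-2-carbaldehyde F3. Colvin homologation of this aldehyde with LiC(N2)SiMe3 (from Me3SiCHN2 and LiN(i-Pr)2, THF, –78 to 0 °C) would give the alkyne through an alkylidene carbene, and the route is rejoined at 7, steps 2 and 3 being replaced.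

Further compounds
F0 | step 9 | none | none
F1 | step 10 | rac-5,7-bis(tert-butyldimethylsilyloxy)-2-{4-(tert-butyldimethylsilyloxy)-3-[(2E)-3,7-dimethyl-7-(triethylsilyloxy)oct-2-en-1-yl]phenyl}-2,3-dihydro-4H-chromen-4-one | C/C(=C\Cc1cc(C2CC(=O)c3c(O[Si](C)(C)C(C)(C)C)cc(O[Si](C)(C)C(C)(C)C)cc3O2)ccc1O[Si](C)(C)C(C)(C)C)CCCC(C)(C)O[Si](CC)(CC)CC
F2 | step 10 | (2R)-5,7-bis(tert-butyldimethylsilyloxy)-2-{4-(tert-butyldimethylsilyloxy)-3-[(2E)-3,7-dimethyl-7-(triethylsilyloxy)oct-2-en-1-yl]phenyl}-2,3-dihydro-4H-chromen-4-one | C/C(=C\Cc1cc([C@H]2CC(=O)c3c(O[Si](C)(C)C(C)(C)C)cc(O[Si](C)(C)C(C)(C)C)cc3O2)ccc1O[Si](C)(C)C(C)(C)C)CCCC(C)(C)O[Si](CC)(CC)CC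
F3 | step 2 | 5,7-bis(tert-butyldimethylsilyloxy)-4-oxo-4H-chromene-2-carbaldehyde | O=Cc1cc(=O)c2c(O[Si](C)(C)C(C)(C)C)cc(O[Si](C)(C)C(C)(C)C)cc2o1
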